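**Retrosynthetic overview**
1. Target ⇐ acetylation and desilylation of the TBS-protected dienoate; its C2=C3 bond ⇐ E1cB dehydration (via the mesylate) of a β-hydroxy ester.
2. Key C2–C3 bond: intermolecular aldol addition of the lithium enolate of methyl (S)-7-(TBS-oxy)-6-methylheptanoate to (E)-7-(furan-3-yl)-4-methylhept-4-enal.
3. Aldehyde ⇐ Johnson–Claisen rearrangement (sets the 6E trisubstituted alkene) of the isopropenyl carbinol made from 3-(furan-3-yl)propanal, itself from 3-furaldehyde (Wittig, hydrogenation, DIBAL).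
4. Ester ⇐ (R)-Roche ester (sole source of the S centre): silylation, DIBAL, Wittig with the 3-carboxypropyl ylide, esterification, hydrogenation.
5. Rings: none is formed; the furan is bought intact in 3-furaldehyde and carried through.

Assumption: LDA, NaHMDS, DIBAL-H, TBAF and isopropenylmagnesium bromide are used as purchased solutions; 7, 22 and 23 are carried as stereoisomer mixtures because those centres are destroyed later.

**Route**

Step 1
Reactants: 1 furan-3-carbaldehyde; 2 ethyl (triphenylphosphoranylidene)acetate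
Product: 3 ethyl (E)-3-(furan-3-yl)prop-2-enoate
Conditions: CH2Cl2, rt, 16 h
Reagents that add atoms: none
Why: Wittig olefination with a stabilised ylide runs under neutral conditions that the furan tolerates and gives the E-acrylate (geometry is irrelevant, the alkene is reduced next).

Step 2
Reactants: 3 ethyl (E)-3-(furan-3-yl)prop-2-enoate
Product: 4 ethyl 3-(furan-3-yl)propanoate
Conditions: H2 (1 atm), 5% Pd/C, EtOAc, rt, stopped after 1 equiv H2
Reagents that add atoms: none
Why: Catalytic hydrogenation reduces the conjugated disubstituted C=C much faster than the aromatic furan at 1 atm in a neutral solvent.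

Step 3
Reactants: 4 ethyl 3-(furan-3-yl)propanoate
Product: 5 3-(furan-3-yl)propanal
Conditions: DIBAL-H (1.1 equiv), CH2Cl2, −78 °C; then H2O, aq. Rochelle salt
Reagents that add atoms: none
Why: DIBAL partial reduction; the tetrahedral aluminium hemiacetal is stable at −78 °C and releases the aldehyde only on work-up.

Step 4
Reactants: 5 3-(furan-3-yl)propanal; 6 isopropenylmagnesium bromide
Product: 7 rac-5-(furan-3-yl)-2-methylpent-1-en-3-ol
Conditions: THF, −78 → 0 °C; then H2O
Reagents that add atoms: none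
Why: Grignard 1,2-addition to an unhindered aldehyde gives the isopropenyl carbinol; it is left racemic because this centre is destroyed in step 5.

Step 5
Reactants: 7 rac-5-(furan-3-yl)-2-methylpent-1-en-3-ol; 8 triethyl orthoacetate
Product: 11 ethyl (E)-7-(furan-3-yl)-4-methylhept-4-enoate, via mixed orthoester 9 (not isolated), via ketene acetal 10 (not isolated)
Conditions: 8 (6 equiv, neat), EtCO2H (cat.), 140 °C, EtOH distilled off
Reagents that add atoms: none
Why: Johnson–Claisen (orthoester) rearrangement through a chair [3,3] transition state with the furylethyl group pseudo-equatorial gives the E-trisubstituted alkene (typically >95:5) and adds the two-carbon ester arm.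

Step 6
Reactants: 11 ethyl (E)-7-(furan-3-yl)-4-methylhept-4-enoate
Product: 12 (E)-7-(furan-3-yl)-4-methylhept-4-enal
Conditions: DIBAL-H (1.1 equiv), CH2Cl2, −78 °C; then H2O, aq. Rochelle salt
Reagents that add atoms: none
Why: DIBAL partial reduction at −78 °C stops at the aldehyde; the isolated alkene and the furan are inert.

Step 7
Reactants: 13 methyl (R)-3-hydroxy-2-methylpropanoate ((R)-Roche ester)
Product: 14 methyl (R)-3-[(tert-butyldimethylsilyl)oxy]-2-methylpropanoate
Conditions: TBSCl, imidazole, CH2Cl2, 0 °C → rt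
Reagents that add atoms: tert-butyldimethylsilyl chloride (TBSCl), CC(C)(C)[Si](C)(C)Cl
Why: Silylation of the primary alcohol with imidazole is too mild to epimerise the α-centre, which becomes the S centre of the target.

Step 8
Reactants: 14 methyl (R)-3-[(tert-butyldimethylsilyl)oxy]-2-methylpropanoate
Product: 15 (R)-3-[(tert-butyldimethylsilyl)oxy]-2-methylpropanal
Conditions: DIBAL-H (1.05 equiv), CH2Cl2, −78 °C; then H2O, aq. Rochelle salt; used crude at once
Reagents that add atoms: none
Why: DIBAL partial reduction at −78 °C gives the aldehyde without epimerisation provided it is not chromatographed or stored.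

Step 9
Reactants: 15 (R)-3-[(tert-butyldimethylsilyl)oxy]-2-methylpropanal; 16 (3-carboxypropyl)triphenylphosphonium bromide
Product: 18 (4Z,6S)-7-[(tert-butyldimethylsilyl)oxy]-6-methylhept-4-enoic acid, via ylide carboxylate 17 (not isolated)
Conditions: 16, NaHMDS (2 equiv per 16), THF, 0 °C; then 15, −78 °C → rt; then 1 M HCl to pH 4, 0 °C
Reagents that add atoms: none
Why: Wittig olefination with a non-stabilised ylide adds to the aldehyde at −78 °C faster than it enolises it, so the stereocentre is carried through (Z geometry is irrelevant).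

Step 10
Reactants: 18 (4Z,6S)-7-[(tert-butyldimethylsilyl)oxy]-6-methylhept-4-enoic acid
Product: 19 methyl (4Z,6S)-7-[(tert-butyldimethylsilyl)oxy]-6-methylhept-4-enoate
Conditions: MeI, K2CO3, DMF, rt
Reagents that add atoms: iodomethane (MeI), CI
Why: SN2 O-alkylation of the carboxylate under mild base leaves the silyl ether and the stereocentre untouched.

Step 11
Reactants: 19 methyl (4Z,6S)-7-[(tert-butyldimethylsilyl)oxy]-6-methylhept-4-enoate
Product: 20 methyl (S)-7-[(tert-butyldimethylsilyl)oxy]-6-methylheptanoate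
Conditions: H2 (1 atm), 5% Pt/C, EtOAc, rt
Reagents that add atoms: none
Why: Catalytic hydrogenation over Pt (less prone than Pd to alkene migration through the allylic centre) saturates the alkene with the S centre intact.

Step 12
Reactants: 20 methyl (S)-7-[(tert-butyldimethylsilyl)oxy]-6-methylheptanoate; 12 (E)-7-(furan-3-yl)-4-methylhept-4-enal
Product: 22 methyl (6E)-2-[(4S)-5-[(tert-butyldimethylsilyl)oxy]-4-methylpentyl]-9-(furan-3-yl)-3-hydroxy-6-methylnon-6-enoate (mixture of C2/C3 diastereomers), via lithium enolate 21 (not isolated)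
Conditions: LDA (1.1 equiv), THF, −78 °C, 45 min; then 12, −78 °C, 30 min; then AcOH, −78 °C
Reagents that add atoms: none
Why: Intermolecular aldol addition of the kinetic lithium ester enolate to the unhindered aldehyde at −78 °C forms the C2–C3 bond that joins the two fragments; the two new centres form unselectively and are erased in step 14.

Step 13
Reactants: 22 methyl (6E)-2-[(4S)-5-[(tert-butyldimethylsilyl)oxy]-4-methylpentyl]-9-(furan-3-yl)-3-hydroxy-6-methylnon-6-enoate
Product: 23 methyl (6E)-2-[(4S)-5-[(tert-butyldimethylsilyl)oxy]-4-methylpentyl]-9-(furan-3-yl)-6-methyl-3-[(methylsulfonyl)oxy]non-6-enoate (mixture of C2/C3 diastereomers)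
Conditions: MsCl, Et3N, CH2Cl2, 0 °C; used crude
Reagents that add atoms: methanesulfonyl chloride (MsCl), CS(=O)(=O)Cl
Why: Mesylation of the secondary alcohol turns the hydroxyl into a leaving group under conditions that the furan and silyl ether tolerate.

Step 14
Reactants: 23 methyl (6E)-2-[(4S)-5-[(tert-butyldimethylsilyl)oxy]-4-methylpentyl]-9-(furan-3-yl)-6-methyl-3-[(methylsulfonyl)oxy]non-6-enoate
Product: 24 methyl (2E,6E)-2-[(4S)-5-[(tert-butyldimethylsilyl)oxy]-4-methylpentyl]-9-(furan-3-yl)-6-methylnona-2,6-dienoate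
Conditions: DBU (3 equiv), THF, rt
Reagents that add atoms: none
Why: E1cB elimination through the ester enolate funnels both diastereomers to the thermodynamically preferred (E)-2-alkyl-2-enoate (ester cis to H, as in tiglates).

Step 15
Reactants: 24 methyl (2E,6E)-2-[(4S)-5-[(tert-butyldimethylsilyl)oxy]-4-methylpentyl]-9-(furan-3-yl)-6-methylnona-2,6-dienoate
Product: 25 methyl (2E,6E)-9-(furan-3-yl)-2-[(4S)-5-hydroxy-4-methylpentyl]-6-methylnona-2,6-dienoate
Conditions: TBAF, AcOH (1:1), THF, 0 °C → rt
Reagents that add atoms: none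
Why: Fluoride-mediated desilylation buffered with AcOH spares the enoate, the methyl ester and the acid-sensitive furan.

Step 16
Reactants: 25 methyl (2E,6E)-9-(furan-3-yl)-2-[(4S)-5-hydroxy-4-methylpentyl]-6-methylnona-2,6-dienoate
Product: 26 methyl (2E,6E)-2-[(4S)-5-acetoxy-4-methylpentyl]-9-(furan-3-yl)-6-methylnona-2,6-dienoate
Conditions: Ac2O, pyridine, DMAP (cat.), CH2Cl2, 0 °C → rt
Reagents that add atoms: acetic anhydride (Ac2O), CC(=O)OC(C)=O
Why: DMAP-catalysed acylation of the primary alcohol gives the acetate without touching the stereocentre or either alkene.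

**Compound list**
1 | furan-3-carbaldehyde | O=Cc1ccoc1 | starting material
2 | ethyl (triphenylphosphoranylidene)acetate | CCOC(=O)C=P(c1ccccc1)(c1ccccc1)c1ccccc1 | starting material
3 | ethyl (E)-3-(furan-3-yl)prop-2-enoate | CCOC(=O)/C=C/c1ccoc1 | intermediate
4 | ethyl 3-(furan-3-yl)propanoate | CCOC(=O)CCc1ccoc1 | intermediate
5 | 3-(furan-3-yl)propanal | O=CCCc1ccoc1 | intermediate
6 | isopropenylmagnesium bromide | CC(=C)[Mg]Br | starting material
7 | rac-5-(furan-3-yl)-2-methylpent-1-en-3-ol | CC(=C)C(O)CCc1ccoc1 | intermediate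
8 | triethyl orthoacetate | CCOC(C)(OCC)OCC | starting material
9 | rac-3-[3-(1,1-diethoxyethoxy)-4-methylpent-4-en-1-yl]furan (mixed orthoester, not isolated) | CCOC(C)(OCC)OC(CCc1ccoc1)C(C)=C | intermediate
10 | rac-3-{3-[(1-ethoxyethenyl)oxy]-4-methylpent-4-en-1-yl}furan (ketene acetal, not isolated) | CCOC(=C)OC(CCc1ccoc1)C(C)=C | intermediate
11 | ethyl (E)-7-(furan-3-yl)-4-methylhept-4-enoate | CCOC(=O)CC/C(C)=C/CCc1ccoc1 | intermediate
12 | (E)-7-(furan-3-yl)-4-methylhept-4-enal | O=CCC/C(C)=C/CCc1ccoc1 | intermediate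
13 | methyl (R)-3-hydroxy-2-methylpropanoate | COC(=O)[C@H](C)CO | starting material
14 | methyl (R)-3-[(tert-butyldimethylsilyl)oxy]-2-methylpropanoate | COC(=O)[C@H](C)CO[Si](C)(C)C(C)(C)C | intermediate
15 | (R)-3-[(tert-butyldimethylsilyl)oxy]-2-methylpropanal | O=C[C@H](C)CO[Si](C)(C)C(C)(C)C | intermediate
16 | (3-carboxypropyl)triphenylphosphonium bromide | [Br-].OC(=O)CCC[P+](c1ccccc1)(c1ccccc1)c1ccccc1 | starting material
17 | sodium 4-(triphenylphosphoranylidene)butanoate (ylide carboxylate, not isolated) | [Na+].[O-]C(=O)CCC=P(c1ccccc1)(c1ccccc1)c1ccccc1 | intermediate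
18 | (4Z,6S)-7-[(tert-butyldimethylsilyl)oxy]-6-methylhept-4-enoic acid | OC(=O)CC/C=C\[C@H](C)CO[Si](C)(C)C(C)(C)C | intermediate
19 | methyl (4Z,6S)-7-[(tert-butyldimethylsilyl)oxy]-6-methylhept-4-enoate | COC(=O)CC/C=C\[C@H](C)CO[Si](C)(C)C(C)(C)C | intermediate
20 | methyl (S)-7-[(tert-butyldimethylsilyl)oxy]-6-methylheptanoate | COC(=O)CCCC[C@H](C)CO[Si](C)(C)C(C)(C)C | intermediate
21 | lithium enolate of 20 (enolate geometry not specified, not isolated) | [Li+].[O-]C(OC)=CCCC[C@H](C)CO[Si](C)(C)C(C)(C)C | intermediate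
22 | methyl (6E)-2-[(4S)-5-[(tert-butyldimethylsilyl)oxy]-4-methylpentyl]-9-(furan-3-yl)-3-hydroxy-6-methylnon-6-enoate, mixture at C2/C3 | COC(=O)C(CCC[C@H](C)CO[Si](C)(C)C(C)(C)C)C(O)CC/C(C)=C/CCc1ccoc1 | intermediate
23 | methyl (6E)-2-[(4S)-5-[(tert-butyldimethylsilyl)oxy]-4-methylpentyl]-9-(furan-3-yl)-6-methyl-3-[(methylsulfonyl)oxy]non-6-enoate, mixture at C2/C3 | COC(=O)C(CCC[C@H](C)CO[Si](C)(C)C(C)(C)C)C(OS(C)(=O)=O)CC/C(C)=C/CCc1ccoc1 | intermediate
24 | methyl (2E,6E)-2-[(4S)-5-[(tert-butyldimethylsilyl)oxy]-4-methylpentyl]-9-(furan-3-yl)-6-methylnona-2,6-dienoate | COC(=O)/C(=C/CC/C(C)=C/CCc1ccoc1)CCC[C@H](C)CO[Si](C)(C)C(C)(C)C | intermediate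
25 | methyl (2E,6E)-9-(furan-3-yl)-2-[(4S)-5-hydroxy-4-methylpentyl]-6-methylnona-2,6-dienoate | COC(=O)/C(=C/CC/C(C)=C/CCc1ccoc1)CCC[C@H](C)CO | intermediate
26 | methyl (2E,6E)-2-[(4S)-5-acetoxy-4-methylpentyl]-9-(furan-3-yl)-6-methylnona-2,6-dienoate | COC(=O)/C(=C/CC/C(C)=C/CCc1ccoc1)CCC[C@H](C)COC(C)=O | target

**Totals**
Total step count: 16. Longest linear sequence: 11 steps (steps 1–6, then 12–16, from furan-3-carbaldehyde); the Roche-ester branch is 10 steps.

**Three steps most likely to fail, with fallbacks**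

Step 14 (E/Z ratio of the elimination; a Z-isomer would be hard to separate). The fallback sets out from 20, uses aldehyde 12, and comes back at 24, replacing steps 12–14. Ester 20 is enolised with LDA (THF, −78 °C) and brominated with CBr4 to give methyl (6S)-2-bromo-7-[(tert-butyldimethylsilyl)oxy]-6-methylheptanoate F1. Heating with PPh3 in toluene at 90 °C gives [(6S)-7-[(tert-butyldimethylsilyl)oxy]-1-methoxy-6-methyl-1-oxoheptan-2-yl]triphenylphosphonium bromide F2. Aqueous NaOH/CH2Cl2 then gives the stabilised ylide methyl (6S)-7-[(tert-butyldimethylsilyl)oxy]-6-methyl-2-(triphenylphosphoranylidene)heptanoate F3. Wittig olefination of F3 with 12 in toluene at 90 °C gives 24 directly, with the E-selectivity typical of α-alkyl stabilised ylides (≥95:5).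

Step 9 (partial epimerisation of the α-chiral aldehyde 15, or a modest yield with the carboxylate ylide). The fallback sets out from 14 and comes back at 19, with the stereocentre never α to a carbonyl. LiBH4 (THF, MeOH) reduces 14 to (S)-3-[(tert-butyldimethylsilyl)oxy]-2-methylpropan-1-ol F4. I2, PPh3 and imidazole give (R)-tert-butyl(3-iodo-2-methylpropoxy)dimethylsilane F5. PPh3 in refluxing MeCN gives [(2R)-3-[(tert-butyldimethylsilyl)oxy]-2-methylpropyl]triphenylphosphonium iodide F6. NaHMDS (THF, −78 °C) gives (R)-{3-[(tert-butyldimethylsilyl)oxy]-2-methylpropylidene}triphenylphosphorane F7, which is condensed in the same flask with commercial methyl 4-oxobutanoate to give 19.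

Step 2 (over-reduction of the furan ring, or incomplete reduction). The fallback sets out from 1 and comes back at 4 without any hydrogenation in the presence of the furan. NaBH4 (MeOH, 0 °C) gives furan-3-ylmethanol F8. PBr3 (Et2O, 0 °C) gives 3-(bromomethyl)furan F9, used at once. Alkylation of sodium diethyl malonate (NaH, THF) gives diethyl 2-(furan-3-ylmethyl)propanedioate F10. Krapcho dealkoxycarbonylation (LiCl, H2O, DMSO, 150 °C) gives 4.

**Further compounds**
F1 | step 14 | methyl (6S)-2-bromo-7-[(tert-butyldimethylsilyl)oxy]-6-methylheptanoate (C2 epimers) | COC(=O)C(Br)CCC[C@H](C)CO[Si](C)(C)C(C)(C)C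
F2 | step 14 | [(6S)-7-[(tert-butyldimethylsilyl)oxy]-1-methoxy-6-methyl-1-oxoheptan-2-yl]triphenylphosphonium bromide | [Br-].COC(=O)C(CCC[C@H](C)CO[Si](C)(C)C(C)(C)C)[P+](c1ccccc1)(c1ccccc1)c1ccccc1
F3 | step 14 | methyl (6S)-7-[(tert-butyldimethylsilyl)oxy]-6-methyl-2-(triphenylphosphoranylidene)heptanoate | COC(=O)C(CCC[C@H](C)CO[Si](C)(C)C(C)(C)C)=P(c1ccccc1)(c1ccccc1)c1ccccc1
F4 | step 9 | (S)-3-[(tert-butyldimethylsilyl)oxy]-2-methylpropan-1-ol | OC[C@H](C)CO[Si](C)(C)C(C)(C)C
F5 | step 9 | (R)-tert-butyl(3-iodo-2-methylpropoxy)dimethylsilane | IC[C@H](C)CO[Si](C)(C)C(C)(C)C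
F6 | step 9 | [(2R)-3-[(tert-butyldimethylsilyl)oxy]-2-methylpropyl]triphenylphosphonium iodide | [I-].c1ccccc1[P+](c1ccccc1)(c1ccccc1)C[C@H](C)CO[Si](C)(C)C(C)(C)C
F7 | step 9 | (R)-{3-[(tert-butyldimethylsilyl)oxy]-2-methylpropylidene}triphenylphosphorane | c1ccccc1P(c1ccccc1)(c1ccccc1)=C[C@H](C)CO[Si](C)(C)C(C)(C)C
F8 | step 2 | furan-3-ylmethanol | OCc1ccoc1
F9 | step 2 | 3-(bromomethyl)furan | BrCc1ccoc1
F10 | step 2 | diethyl 2-(furan-3-ylmethyl)propanedioate | CCOC(=O)C(Cc1ccoc1)C(=O)OCC
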